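The closed, stirred vessel, the ochre flask, held starting material at 1.2 M, reagent at 1.44 M, free catalyst at 2.4 mM and added ligand at 1.4 mM. The green run differed in free catalyst, at 1.6 mM.

| run | time / h | target / % | starting material / % |
|---|---|---|---|
| ochre | 1.00 | 0.4 | 99.5 |
| ochre | 3.00 | 1.6 | 98.5 |
| ochre | 5.00 | 2.2 | 97.5 |
| ochre | 8.00 | 3.5 | 96.3 |
| ochre | 12.0 | 5.5 | 93.9 |
| ochre | 15.0 | 7.5 | 92.8 |
| green | 3.00 | 1.2 | 99.0 |
| green | 10.0 | 3.6 | 96.4 |
| green | 15.0 | 4.9 | 95.3 |
| green | 25.0 | 7.5 | 92.5 |
| green | 40.0 | 11.5 | 88.5 |
| green | 50.0 | 14.1 | 85.2 |

(each reading ± 0.3 percentage points)

- no earlier run changes the charge of reagent; that part of a forecast is a guess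

- apparent order in reagent when 50% of the starting material are converted (percent change of the rate of making target for one percent more reagent charged)

I followed the rate of the ochre flask. Over its first 15.0 h it averaged 0.00500 /h as a fraction of the charge. Its target then read 1.53 times green's at that time, against a catalyst ratio of 1.50, with a scatter of 0.3 percentage points on each reading.

I reckoned with two slowing factors. At the mark of 50% conversion, the starting material factor was 50.0%, and the reagent factor, the fraction of its charge left, was 0.583. I wrote the rate as start rate times the first factor times the second raised to n, the local order in reagent. With n at one, I reckoned 0.291 of the start rate at the mark for the ochre flask.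

The reagent factor also answered the question. Define the lever as the reagent charge over what remains of it at the mark: 1.71. At a fixed conversion, with n taken as the local order in the reagent remaining, the apparent order is n times this lever. No run changed the reagent, so I left n unread; first order gave 1.71.

The forecast used the same lever, 1.71, with this local order: “I take a local order of about 0.8, allowing for possible saturation”. It gave 1.4.

The flask gave 0.96.

    starting material + free catalyst ⇌ catalyst intermediate A (K = 12.0 /M, k = 80.0 /M/h)
    catalyst intermediate A → catalyst intermediate B (k = 3.80 /h)
    reagent + catalyst intermediate B ⇌ catalyst intermediate C (K = 0.220 /M, k = 12.0 /M/h)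
    catalyst intermediate C ⇌ free catalyst + target (K = 0.480 M, k = 73.0 /h)
    free catalyst + added ligand ⇌ idle complex (K = 430 /M, k = 140 /M/h)

Divided by the lever, that made n 0.560. At 0.500 d in the ochre flask, with starting material at 94.3%, catalyst intermediate A held 58.7% of the catalyst. By 5.00 d in that flask, with reagent at 65.0% of its charge, the resting state had passed to catalyst intermediate B, at 50.1% against 32.3% for catalyst intermediate A. At 70% conversion the lever was 2.40, and this n put the rate at 0.497 of its value at the mark; the flask gave 0.48.

The numbers in the tables were computed with constants of no real substance, noise included.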